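The constants of the two gas steps are hidden, but the runs below yield their ratio, and a dispute over this flask turns on that ratio.

| flask | starting material | gas phase | protic impurity | remark | time |
|---|---|---|---|---|---|
| birch | 1.6 M | 200 mM (held) | 0.22 M | run made earlier |  |
| larch | 1.6 M | 200 mM (held) | 0.35 M | run made earlier |  |
| flask | 1.6 M | 200 mM (held) | 0.160 M |  | 25 min |

| run | time / min | target / % | starting material / % |
|---|---|---|---|
| birch | 1.00 | 2.1 | 95.1 |
| birch | 3.00 | 10.8 | 83.9 |
| birch | 5.00 | 18.4 | 73.3 |
| birch | 8.00 | 28.4 | 60.1 |
| birch | 12.0 | 38.0 | 46.0 |
| birch | 15.0 | 44.3 | 37.3 |
| larch | 2.50 | 8.6 | 84.4 |
| larch | 5.00 | 18.4 | 69.9 |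
| larch | 8.00 | 27.6 | 55.4 |
| larch | 10.0 | 33.0 | 48.4 |
| larch | 12.0 | 36.3 | 41.5 |
| larch | 15.0 | 42.0 | 33.0 |

(scatter of a reading: 0.3 percentage points)

- at the start none of the gas is dissolved
- what may be going on: gas phase <-> dissolved gas; target <-> isomer of the product; starting material + dissolved gas -> target; starting material + protic impurity -> quenched substrate

- how much target there is at 25 min, in percent of the starting material charged
- concentration of dissolved gas in solution at 6.0 min, in percent of saturation
- the change that raises the amount of target at 25 min, in percent of the starting material charged most ("none" if none brings more than 2 percentage points) (spring / midnight / none)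
- amount of target at 25 min, in percent of the starting material charged, after midnight

- spring: doubling the saturation concentration of gas phase, all else as stated
- midnight: doubling the transfer coefficient of the gas phase, all else as stated

One chemist holds that transfer is too slow, so that [dissolved gas] sits far below saturation; she points to the birch run, with target at 2.1% after 1.00 min and 10.8% after 3.00 min, a slow start. The other holds that the solution stays close to saturation, making the uptake pseudo-first-order in starting material; he points to the loss constant of starting material in birch, 0.0675 min⁻¹ between 3.00 min and 5.00 min and 0.0699 min⁻¹ between 12.0 min and 15.0 min.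

My reckoning removes the quench first. Larch, with more protic impurity, has lost more to side paths than birch by 15.0 min, and scaling that difference by the charges puts the quenched substrate in birch at about 11.2%. Protic impurity therefore decays at about 0.112 min⁻¹, and the quench takes 0.0143 min⁻¹ of the early constant and 0.00496 min⁻¹ of the late one. The uptake constants that remain, proportional to [dissolved gas], are 0.0532 min⁻¹ at 1.26 M and 0.0649 min⁻¹ at 0.666 M.

While dissolved gas is made as fast as it is used, its level, [dissolved gas] over saturation, equals h/(h+[starting material]). Here h, the half-level amount, is the [starting material] at which the level is 0.5. The two constants give h = 2.03 M, a rough value resting on a small difference of readings.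

The charge of 1.6 M lies below it, so by this rule the made-as-fast-as-used level stands above 0.5 in this flask. With [starting material] near 1.10 M at 6.0 min, read from birch as a stand-in, I reckon 64.9% of saturation for this flask. At that [starting material], doubling the transfer coefficient multiplies [dissolved gas] by 1.21, less than the doubling of [dissolved gas] that spring brings at an unchanged level, so I choose spring. The first chemist keeps the first minute, when the run starts with none of the gas dissolved.

The forecast leans her way, “so gas transfer is partly limiting”, with 57% of target, 43% of saturation, spring as the best change and 63% after midnight, and its level differs from mine.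

The flask gives 58.3% of target and 65.7% of saturation; spring is best, adding 12 percentage points against 3.5 points for midnight, which reaches 61.8%.

    gas phase ⇌ dissolved gas, rate k1*(csat - [dissolved gas]) (kL = 0.970 min⁻¹)
    target ⇌ isomer of the product (K = 0.330, k = 0.0360 min⁻¹)
    starting material + dissolved gas → target (k = 0.430 M⁻¹ min⁻¹)
    starting material + protic impurity → quenched substrate (k = 0.100 M⁻¹ min⁻¹)

In this flask at 12.5 min, 46.0% of starting material gives by the same rule 0.147 M of dissolved gas, and the flask holds 0.149 M. The neighbouring flask is this same flask read at 10 min, with 54.3% of starting material and 34.0% of target. The rule gives it a level of 70.0%, or 0.140 M of dissolved gas, and that flask holds 0.142 M.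

All runs stem from a simulated flask with made-up constants, noise included.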